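**Retrosynthetic overview**
- The strategy rests on ring B of the chromone (C-4a, C-5, C-6, C-7, C-8, C-8a): a 2,4-dioxygenated aryl ketone tied to the rest only through the C-4a–C-4 bond, so its six carbons can be grown on an ethynyl ketone at C-4.
- Last operations: the three benzyl ethers are removed, and before that ring C is closed by inserting C-2 (from DMF) between C-3 and O-1.
- Ring B: [4+2] cycloaddition of the terminal ynone with 1-methoxy-1,3-bis(trimethylsilyloxy)buta-1,3-diene (bonds C-4a–C-8a and C-5–C-6), then aromatisation.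
- Ynone: from a 2-substituted succinate with two differentiated acyl groups; the thioester at Ca is coupled with the ring A boronic acid, then the tert-butyl ester becomes a thioester and is alkynylated.
- Ca: auxiliary-controlled alkylation of the 3,3-diarylpropanoyl imide (from aryl-copper addition to the cinnamoyl imide) with tert-butyl bromoacetate. Ring A and the two phenol rings are bought, ring B is built, ring C is closed last.

Key step: step 15

Remark on the chemistry: locants C-2 to C-8a are those of the chromone in the target, ring A is the 2-hydroxy-4-methoxyphenyl ketone ring and Ca is the stereocentre. Ca keeps one spatial arrangement from step 4 onward; its descriptor is S while its neighbour is a CH2 group and becomes R in step 16 only because C-3 then outranks the diarylmethyl group.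

**Step 1**
Reactants: 1 4-(benzyloxy)benzaldehyde; 2 malonic acid
Product: 3 (E)-3-[4-(benzyloxy)phenyl]prop-2-enoic acid
Conditions: pyridine, piperidine (cat.), 100 °C; then aq HCl
Reagents that add atoms: none
Why: Knoevenagel–Doebner condensation with decarboxylation should give the (E)-cinnamic acid from an electron-rich benzaldehyde.

**Step 2**
Reactants: 3 (E)-3-[4-(benzyloxy)phenyl]prop-2-enoic acid; 4 (S)-4-benzyl-2-oxazolidinone
Product: 6 (4S)-4-benzyl-3-{(E)-3-[4-(benzyloxy)phenyl]prop-2-enoyl}-1,3-oxazolidin-2-one, via mixed pivalic anhydride 5 (not isolated)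
Conditions: t-BuCOCl, Et3N, THF, −20 °C; then 4, LiCl, rt
Reagents that add atoms: none
Why: N-acylation of the oxazolidinone through the mixed pivalic anhydride with LiCl/Et3N is the standard mild route to N-enoyl imides, the hindered pivaloyl carbonyl not being attacked.

**Step 3**
Reactants: 6 (4S)-4-benzyl-3-{(E)-3-[4-(benzyloxy)phenyl]prop-2-enoyl}-1,3-oxazolidin-2-one; 7 1-(benzyloxy)-4-bromobenzene
Product: 9 (4S)-4-benzyl-3-{3,3-bis[4-(benzyloxy)phenyl]propanoyl}-1,3-oxazolidin-2-one, via 4-(benzyloxy)phenylmagnesium bromide 8 (not isolated)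
Conditions: 7, Mg, THF, reflux; then CuBr·SMe2 (20 mol%), THF–Me2S, −40 °C, add 6, to 0 °C; then 1 M HCl
Reagents that add atoms: none
Why: Copper-catalysed conjugate addition of an aryl Grignard reagent to an N-cinnamoyl oxazolidinone is well established, and since both β-aryl groups are the same no stereocentre is formed.

**Step 4**
Reactants: 9 (4S)-4-benzyl-3-{3,3-bis[4-(benzyloxy)phenyl]propanoyl}-1,3-oxazolidin-2-one
Product: 11 tert-butyl (3S)-3-{bis[4-(benzyloxy)phenyl]methyl}-4-[(4S)-4-benzyl-2-oxo-1,3-oxazolidin-3-yl]-4-oxobutanoate, via sodium (Z)-enolate 10 (not isolated)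
Conditions: NaN(SiMe3)2, THF, −78 °C; BrCH2CO2t-Bu, −78 → −40 °C
Reagents that add atoms: tert-butyl bromoacetate CC(C)(C)OC(=O)CBr
Why: Oxazolidinone-imide enolate alkylation (Evans alkylation), in which the chelated sodium (Z)-enolate is alkylated on the face opposite the C-4 benzyl group of the (S)-auxiliary, which should set Ca as (3S), the arrangement of the target.

**Step 5**
Reactants: 11 tert-butyl (3S)-3-{bis[4-(benzyloxy)phenyl]methyl}-4-[(4S)-4-benzyl-2-oxo-1,3-oxazolidin-3-yl]-4-oxobutanoate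
Product: 12 tert-butyl (3S)-3-{bis[4-(benzyloxy)phenyl]methyl}-4-(ethylsulfanyl)-4-oxobutanoate
Conditions: EtSH, n-BuLi, THF, 0 °C; then 1 M HCl
Reagents that add atoms: ethanethiol CCS
Why: Thiolysis of the imide by lithium ethanethiolate, a small, strongly nucleophilic and weakly basic reagent, should cleave the exocyclic acyl group to the thioester without epimerising Ca or touching the tert-butyl ester, and auxiliary 4 is recovered.

**Step 6**
Reactants: 13 2-bromo-5-methoxyphenol
Product: 14 2-(benzyloxy)-1-bromo-4-methoxybenzene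
Conditions: BnBr, K2CO3, DMF, rt
Reagents that add atoms: benzyl bromide BrCc1ccccc1
Why: Williamson etherification of the phenol.

**Step 7**
Reactants: 14 2-(benzyloxy)-1-bromo-4-methoxybenzene
Product: 16 [2-(benzyloxy)-4-methoxyphenyl]boronic acid, via 2-(benzyloxy)-4-methoxyphenyllithium 15 (not isolated)
Conditions: n-BuLi, THF, −78 °C; B(Oi-Pr)3, −78 °C → rt; then 1 M HCl
Reagents that add atoms: triisopropyl borate CC(C)OB(OC(C)C)OC(C)C; water O
Why: Bromine–lithium exchange at −78 °C outruns any attack on the benzyl ether, and borylation followed by hydrolysis gives the boronic acid.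

**Step 8**
Reactants: 12 tert-butyl (3S)-3-{bis[4-(benzyloxy)phenyl]methyl}-4-(ethylsulfanyl)-4-oxobutanoate; 16 [2-(benzyloxy)-4-methoxyphenyl]boronic acid
Product: 17 tert-butyl (3S)-4-[2-(benzyloxy)-4-methoxyphenyl]-3-{bis[4-(benzyloxy)phenyl]methyl}-4-oxobutanoate
Conditions: Pd2(dba)3 (2.5 mol%), P(2-furyl)3 (15 mol%), Cu(O2CC4H3S) (copper thiophene-2-carboxylate, 1.6 equiv), THF, 50 °C
Reagents that add atoms: none
Why: Liebeskind–Srogl coupling of a thioester with a boronic acid forms the ring A ketone under neutral, base-free conditions, so the stereocentre next to the acyl group and the tert-butyl ester should stay intact.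

**Step 9**
Reactants: 17 tert-butyl (3S)-4-[2-(benzyloxy)-4-methoxyphenyl]-3-{bis[4-(benzyloxy)phenyl]methyl}-4-oxobutanoate
Product: 18 (3S)-4-[2-(benzyloxy)-4-methoxyphenyl]-3-{bis[4-(benzyloxy)phenyl]methyl}-4-oxobutanoic acid
Conditions: CF3CO2H–CH2Cl2 (1:4), 0 °C → rt
Reagents that add atoms: none
Why: Acidolysis of the tert-butyl ester with loss of isobutene leaves benzyl aryl ethers and the ketone untouched at room temperature.

**Step 10**
Reactants: 18 (3S)-4-[2-(benzyloxy)-4-methoxyphenyl]-3-{bis[4-(benzyloxy)phenyl]methyl}-4-oxobutanoic acid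
Product: 19 S-ethyl (3S)-4-[2-(benzyloxy)-4-methoxyphenyl]-3-{bis[4-(benzyloxy)phenyl]methyl}-4-oxobutanethioate
Conditions: EtSH, DCC, DMAP (cat.), CH2Cl2, 0 °C → rt
Reagents that add atoms: ethanethiol CCS
Why: Steglich thioesterification, in which the thiol intercepts the carbodiimide-activated γ-keto acid at 0 °C before the ketone can take part.

**Step 11**
Reactants: 19 S-ethyl (3S)-4-[2-(benzyloxy)-4-methoxyphenyl]-3-{bis[4-(benzyloxy)phenyl]methyl}-4-oxobutanethioate
Product: 20 (2S)-1-[2-(benzyloxy)-4-methoxyphenyl]-2-{bis[4-(benzyloxy)phenyl]methyl}-6-(trimethylsilyl)hex-5-yne-1,4-dione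
Conditions: Me3SiC≡CH, PdCl2(dppf) (10 mol%), P(2-furyl)3 (25 mol%), CuI (1.7 equiv), Et3N, DMF, 50 °C
Reagents that add atoms: ethynyltrimethylsilane C#C[Si](C)(C)C
Why: Palladium/copper-mediated coupling of a thioester with a terminal alkyne (Fukuyama-type alkynylation) gives the ynone, while the aryl ketone, which an alkynyl-metal nucleophile would attack, does not react.

**Step 12**
Reactants: 20 (2S)-1-[2-(benzyloxy)-4-methoxyphenyl]-2-{bis[4-(benzyloxy)phenyl]methyl}-6-(trimethylsilyl)hex-5-yne-1,4-dione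
Product: 21 (2S)-1-[2-(benzyloxy)-4-methoxyphenyl]-2-{bis[4-(benzyloxy)phenyl]methyl}hex-5-yne-1,4-dione
Conditions: Na2B4O7·10H2O (10 mol%), MeOH–THF, 0 °C → rt
Reagents that add atoms: none
Why: Borax-buffered protodesilylation of the silyl ynone runs near neutral pH, which should avoid conjugate addition of methoxide to the terminal ynone and enolisation at Ca.

**Step 13**
Reactants: 22 methyl acetoacetate
Product: 23 methyl (E)-3-(trimethylsilyloxy)but-2-enoate
Conditions: Me3SiCl, Et3N, hexane, rt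
Reagents that add atoms: chlorotrimethylsilane C[Si](C)(C)Cl
Why: O-silylation of the enol of the β-keto ester gives the silyl enol ether.

**Step 14**
Reactants: 23 methyl (E)-3-(trimethylsilyloxy)but-2-enoate
Product: 25 1-methoxy-1,3-bis(trimethylsilyloxy)buta-1,3-diene, via lithium dienolate 24 (not isolated)
Conditions: LiN(i-Pr)2, THF, −78 °C; Me3SiCl, −78 °C → rt; distil, use fresh
Reagents that add atoms: chlorotrimethylsilane C[Si](C)(C)Cl
Why: γ-Deprotonation to the dienolate followed by O-silylation is the standard preparation of 1-alkoxy-1,3-bis(silyloxy) dienes.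

**Step 15**
Reactants: 21 (2S)-1-[2-(benzyloxy)-4-methoxyphenyl]-2-{bis[4-(benzyloxy)phenyl]methyl}hex-5-yne-1,4-dione; 25 1-methoxy-1,3-bis(trimethylsilyloxy)buta-1,3-diene
Product: 27 (2S)-1-[2-(benzyloxy)-4-methoxyphenyl]-2-{bis[4-(benzyloxy)phenyl]methyl}-4-(2,4-dihydroxyphenyl)butane-1,4-dione, via cyclohexadiene cycloadduct 26 (not isolated)
Conditions: 25 (2 equiv), PhMe, 0 °C → 50 °C; then 1 M HCl, THF, rt
Reagents that add atoms: none
Why: The electron-rich diene 25 adds its unsubstituted CH2 terminus to the β-carbon of the ynone (C-5–C-6) and its ketene-acetal carbon to the acyl-bearing alkyne carbon (C-4a–C-8a) in a concerted but strongly asynchronous normal-demand Diels–Alder reaction, giving the 1,4-cyclohexadiene 26. Dilute acid then cleaves the mixed silyl methyl acetal at C-8a with loss of methanol, the dienone tautomerises to the phenol and the second silyl ether is hydrolysed, which leaves O-1 ortho and the C-7 hydroxyl para to the C-4 carbonyl. The closest known reaction type is the benzannulation of 1-alkoxy-1,3-bis(silyloxy)buta-1,3-dienes with acetylenic ketones and esters to resorcinol derivatives. Ring B is closed by intermolecular [4+2] cycloaddition in which the two new bonds join the diene termini to the two alkyne carbons; no stereocentre is created, because the acetal carbon of 26 becomes aromatic. The step needs the regiochemistry given by the matched polarisation of the diene (largest HOMO coefficient at CH2) and the ynone (largest LUMO coefficient at the terminal carbon), and it needs [4+2] rather than a Lewis-acid-type [3+3] or a simple Michael addition, which the absence of any Lewis acid and the unhindered terminal alkyne should secure. Ca, the ring A ketone and the benzyl ethers are spectators under these neutral conditions, so the stereocentre set in step 4 should be carried through.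

**Step 16**
Reactants: 27 (2S)-1-[2-(benzyloxy)-4-methoxyphenyl]-2-{bis[4-(benzyloxy)phenyl]methyl}-4-(2,4-dihydroxyphenyl)butane-1,4-dione
Product: 29 (2R)-1-[2-(benzyloxy)-4-methoxyphenyl]-3,3-bis[4-(benzyloxy)phenyl]-2-(7-hydroxy-4-oxo-4H-chromen-3-yl)propan-1-one, via enaminone 28 (not isolated)
Conditions: BF3·OEt2 (4 equiv), DMF, rt; MeSO2Cl (3 equiv), 50 → 70 °C; then H2O
Reagents that add atoms: N,N-dimethylformamide CN(C)C=O
Why: Vilsmeier-type one-carbon chromone annulation, in which the difluoroboron chelate of the ring B 2-hydroxy ketone makes only the C-3 methylene nucleophilic towards the iminium salt from DMF and MeSO2Cl, and the enaminone closes ring C by attack of O-1 on C-2 with loss of dimethylamine, while the benzyl ether on ring A prevents chelation and so disfavours enolisation next to Ca.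

**Step 17**
Reactants: 29 (2R)-1-[2-(benzyloxy)-4-methoxyphenyl]-3,3-bis[4-(benzyloxy)phenyl]-2-(7-hydroxy-4-oxo-4H-chromen-3-yl)propan-1-one
Product: 30 (2R)-1-(2-hydroxy-4-methoxyphenyl)-2-(7-hydroxy-4-oxo-4H-chromen-3-yl)-3,3-bis(4-hydroxyphenyl)propan-1-one
Conditions: H2 (1 atm), Pd/C (10%), EtOAc–THF, rt
Reagents that add atoms: none
Why: Hydrogenolysis of the three benzyl aryl ethers under neutral conditions should be much faster than reduction of the hindered C-2–C-3 double bond or of the hydrogen-bonded aryl ketone, and it cannot epimerise Ca.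

**Compound list**
1 | 4-(benzyloxy)benzaldehyde | O=Cc1ccc(OCc2ccccc2)cc1 | starting material
2 | malonic acid | OC(=O)CC(=O)O | starting material
3 | (E)-3-[4-(benzyloxy)phenyl]prop-2-enoic acid | OC(=O)/C=C/c1ccc(OCc2ccccc2)cc1 | intermediate
4 | (S)-4-benzyl-2-oxazolidinone | O=C1N[C@@H](Cc2ccccc2)CO1 | starting material
5 | mixed anhydride of 3 with pivalic acid (not isolated) | CC(C)(C)C(=O)OC(=O)/C=C/c1ccc(OCc2ccccc2)cc1 | intermediate
6 | (4S)-4-benzyl-3-{(E)-3-[4-(benzyloxy)phenyl]prop-2-enoyl}-1,3-oxazolidin-2-one | O=C(/C=C/c1ccc(OCc2ccccc2)cc1)N1[C@@H](Cc2ccccc2)COC1=O | intermediate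
7 | 1-(benzyloxy)-4-bromobenzene | Brc1ccc(OCc2ccccc2)cc1 | starting material
8 | 4-(benzyloxy)phenylmagnesium bromide (not isolated) | Br[Mg]c1ccc(OCc2ccccc2)cc1 | intermediate
9 | (4S)-4-benzyl-3-{3,3-bis[4-(benzyloxy)phenyl]propanoyl}-1,3-oxazolidin-2-one | O=C(CC(c1ccc(OCc2ccccc2)cc1)c1ccc(OCc2ccccc2)cc1)N1[C@@H](Cc2ccccc2)COC1=O | intermediate
10 | sodium (Z)-enolate of 9 (not isolated) | [Na+].[O-]/C(=C\C(c1ccc(OCc2ccccc2)cc1)c1ccc(OCc2ccccc2)cc1)N1[C@@H](Cc2ccccc2)COC1=O | intermediate
11 | tert-butyl (3S)-3-{bis[4-(benzyloxy)phenyl]methyl}-4-[(4S)-4-benzyl-2-oxo-1,3-oxazolidin-3-yl]-4-oxobutanoate | CC(C)(C)OC(=O)C[C@@H](C(c1ccc(OCc2ccccc2)cc1)c1ccc(OCc2ccccc2)cc1)C(=O)N1[C@@H](Cc2ccccc2)COC1=O | intermediate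
12 | tert-butyl (3S)-3-{bis[4-(benzyloxy)phenyl]methyl}-4-(ethylsulfanyl)-4-oxobutanoate | CCSC(=O)[C@@H](CC(=O)OC(C)(C)C)C(c1ccc(OCc2ccccc2)cc1)c1ccc(OCc2ccccc2)cc1 | intermediate
13 | 2-bromo-5-methoxyphenol | COc1ccc(Br)c(O)c1 | starting material
14 | 2-(benzyloxy)-1-bromo-4-methoxybenzene | COc1ccc(Br)c(OCc2ccccc2)c1 | intermediate
15 | 2-(benzyloxy)-4-methoxyphenyllithium (not isolated) | [Li]c1ccc(OC)cc1OCc1ccccc1 | intermediate
16 | [2-(benzyloxy)-4-methoxyphenyl]boronic acid | COc1ccc(B(O)O)c(OCc2ccccc2)c1 | intermediate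
17 | tert-butyl (3S)-4-[2-(benzyloxy)-4-methoxyphenyl]-3-{bis[4-(benzyloxy)phenyl]methyl}-4-oxobutanoate | COc1ccc(C(=O)[C@@H](CC(=O)OC(C)(C)C)C(c2ccc(OCc3ccccc3)cc2)c2ccc(OCc3ccccc3)cc2)c(OCc2ccccc2)c1 | intermediate
18 | (3S)-4-[2-(benzyloxy)-4-methoxyphenyl]-3-{bis[4-(benzyloxy)phenyl]methyl}-4-oxobutanoic acid | COc1ccc(C(=O)[C@@H](CC(=O)O)C(c2ccc(OCc3ccccc3)cc2)c2ccc(OCc3ccccc3)cc2)c(OCc2ccccc2)c1 | intermediate
19 | S-ethyl (3S)-4-[2-(benzyloxy)-4-methoxyphenyl]-3-{bis[4-(benzyloxy)phenyl]methyl}-4-oxobutanethioate | COc1ccc(C(=O)[C@@H](CC(=O)SCC)C(c2ccc(OCc3ccccc3)cc2)c2ccc(OCc3ccccc3)cc2)c(OCc2ccccc2)c1 | intermediate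
20 | (2S)-1-[2-(benzyloxy)-4-methoxyphenyl]-2-{bis[4-(benzyloxy)phenyl]methyl}-6-(trimethylsilyl)hex-5-yne-1,4-dione | COc1ccc(C(=O)[C@@H](CC(=O)C#C[Si](C)(C)C)C(c2ccc(OCc3ccccc3)cc2)c2ccc(OCc3ccccc3)cc2)c(OCc2ccccc2)c1 | intermediate
21 | (2S)-1-[2-(benzyloxy)-4-methoxyphenyl]-2-{bis[4-(benzyloxy)phenyl]methyl}hex-5-yne-1,4-dione (key-step precursor) | COc1ccc(C(=O)[C@@H](CC(=O)C#C)C(c2ccc(OCc3ccccc3)cc2)c2ccc(OCc3ccccc3)cc2)c(OCc2ccccc2)c1 | intermediate
22 | methyl acetoacetate | CC(=O)CC(=O)OC | starting material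
23 | methyl (E)-3-(trimethylsilyloxy)but-2-enoate | C/C(O[Si](C)(C)C)=C\C(=O)OC | intermediate
24 | lithium dienolate of 23 (not isolated) | [Li+].C=C(O[Si](C)(C)C)/C=C(/[O-])OC | intermediate
25 | 1-methoxy-1,3-bis(trimethylsilyloxy)buta-1,3-diene | C=C(O[Si](C)(C)C)/C=C(/O[Si](C)(C)C)OC | intermediate
26 | (2S)-1-[2-(benzyloxy)-4-methoxyphenyl]-2-{bis[4-(benzyloxy)phenyl]methyl}-4-[6-methoxy-4,6-bis(trimethylsilyloxy)cyclohexa-1,4-dien-1-yl]butane-1,4-dione, both epimers at the acetal carbon (not isolated) | COc1ccc(C(=O)[C@@H](CC(=O)C2=CCC(O[Si](C)(C)C)=CC2(OC)O[Si](C)(C)C)C(c2ccc(OCc3ccccc3)cc2)c2ccc(OCc3ccccc3)cc2)c(OCc2ccccc2)c1 | intermediate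
27 | (2S)-1-[2-(benzyloxy)-4-methoxyphenyl]-2-{bis[4-(benzyloxy)phenyl]methyl}-4-(2,4-dihydroxyphenyl)butane-1,4-dione (key-step product) | COc1ccc(C(=O)[C@@H](CC(=O)c2ccc(O)cc2O)C(c2ccc(OCc3ccccc3)cc2)c2ccc(OCc3ccccc3)cc2)c(OCc2ccccc2)c1 | intermediate
28 | (2R)-1-[2-(benzyloxy)-4-methoxyphenyl]-2-{bis[4-(benzyloxy)phenyl]methyl}-4-(2,4-dihydroxyphenyl)-3-[(dimethylamino)methylidene]butane-1,4-dione, drawn without boron (not isolated) | COc1ccc(C(=O)[C@@H](C(=CN(C)C)C(=O)c2ccc(O)cc2O)C(c2ccc(OCc3ccccc3)cc2)c2ccc(OCc3ccccc3)cc2)c(OCc2ccccc2)c1 | intermediate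
29 | (2R)-1-[2-(benzyloxy)-4-methoxyphenyl]-3,3-bis[4-(benzyloxy)phenyl]-2-(7-hydroxy-4-oxo-4H-chromen-3-yl)propan-1-one | COc1ccc(C(=O)[C@@H](c2coc3cc(O)ccc3c2=O)C(c2ccc(OCc3ccccc3)cc2)c2ccc(OCc3ccccc3)cc2)c(OCc2ccccc2)c1 | intermediate
30 | (2R)-1-(2-hydroxy-4-methoxyphenyl)-2-(7-hydroxy-4-oxo-4H-chromen-3-yl)-3,3-bis(4-hydroxyphenyl)propan-1-one | COc1ccc(C(=O)[C@@H](c2coc3cc(O)ccc3c2=O)C(c2ccc(O)cc2)c2ccc(O)cc2)c(O)c1 | target

**Step count**
Total: 17 steps. Longest linear sequence: 13 steps (steps 1–5, 8–12, 15–17). Steps 6–7 (boronic acid) and 13–14 (diene) are side branches.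

**Steps most likely to fail**

Step 15. The diene may react only as a Michael donor or through its C-2 and C-4 carbons instead of across its termini. The terminal ynone may also oligomerise before cycloaddition, or aromatisation may proceed by loss of silanol, which would leave a methyl ether at O-1. Fallback, from 19 and back at 27: the dioxygenated ring is coupled in instead of built. Commercial 4-bromoresorcinol is protected with MeOCH2Cl and i-Pr2NEt to 1-bromo-2,4-bis(methoxymethoxy)benzene F1. Bromine–lithium exchange (n-BuLi, THF, −78 °C) and B(Oi-Pr)3 with a mild aqueous quench give [2,4-bis(methoxymethoxy)phenyl]boronic acid F2. Thioester 19 is coupled with it under the conditions of step 8 to (2S)-1-[2-(benzyloxy)-4-methoxyphenyl]-2-{bis[4-(benzyloxy)phenyl]methyl}-4-[2,4-bis(methoxymethoxy)phenyl]butane-1,4-dione F3. HCl in MeOH–THF at 40 °C then removes both acetals and returns 27.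

Step 16. Acid-promoted cyclodehydration of the 1,4-diketone to a furan may compete, formylation at the hindered C-3 methylene may be slow, and loss of the ring A benzyl ether would allow chelation-assisted enolisation and hence epimerisation at Ca. Fallback, from 27 and back at 29: aminomethylenation without a Lewis acid. tert-Butoxybis(dimethylamino)methane (Bredereck's reagent, 3 equiv) in THF at 50 °C should convert the C-3 methylene into enaminone 28, which closes to 29 on stirring with AcOH at rt. No compound outside the list is made (F0).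

Step 8. Acyl transfer at the thioester carbon next to the doubly substituted Ca may be slow with an ortho-substituted boronic acid, and protodeboronation of the electron-rich boronic acid may consume it first. Fallback, from 11 and back at 17: LiOH/H2O2 (THF–H2O, 0 °C) cleaves the imide to (2S)-2-{bis[4-(benzyloxy)phenyl]methyl}-4-tert-butoxy-4-oxobutanoic acid F4. MeNHOMe·HCl, EDC and HOBt give tert-butyl (3S)-3-{bis[4-(benzyloxy)phenyl]methyl}-4-[methoxy(methyl)amino]-4-oxobutanoate F5. Aryllithium 15 (from 14 and n-BuLi, THF, −78 °C) should add once to this amide and give 17 after an acidic quench.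

**Further compounds**
F1 | step 15 | 1-bromo-2,4-bis(methoxymethoxy)benzene | COCOc1ccc(Br)c(OCOC)c1
F2 | step 15 | [2,4-bis(methoxymethoxy)phenyl]boronic acid | COCOc1ccc(B(O)O)c(OCOC)c1
F3 | step 15 | (2S)-1-[2-(benzyloxy)-4-methoxyphenyl]-2-{bis[4-(benzyloxy)phenyl]methyl}-4-[2,4-bis(methoxymethoxy)phenyl]butane-1,4-dione | COc1ccc(C(=O)[C@@H](CC(=O)c2ccc(OCOC)cc2OCOC)C(c2ccc(OCc3ccccc3)cc2)c2ccc(OCc3ccccc3)cc2)c(OCc2ccccc2)c1
F0 | step 16 | none | none
F4 | step 8 | (2S)-2-{bis[4-(benzyloxy)phenyl]methyl}-4-tert-butoxy-4-oxobutanoic acid | OC(=O)[C@@H](CC(=O)OC(C)(C)C)C(c1ccc(OCc2ccccc2)cc1)c1ccc(OCc2ccccc2)cc1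
F5 | step 8 | tert-butyl (3S)-3-{bis[4-(benzyloxy)phenyl]methyl}-4-[methoxy(methyl)amino]-4-oxobutanoate | CON(C)C(=O)[C@@H](CC(=O)OC(C)(C)C)C(c1ccc(OCc2ccccc2)cc1)c1ccc(OCc2ccccc2)cc1
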